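The ring Z came out of the earlier runs in falling percentages but rising amounts, the usual high-dilution pattern.

| flask | L | remark | time |
|---|---|---|---|
| spring | 4.2 mM | run made earlier |  |
| noon | 18 mM | run made earlier |  |
| autumn | 74 mM | run made earlier |  |
| maple | 5.0 mM |  | 15 min |
| larch | 10 mM |  | 15 min |
| birch | 20 mM |  | 15 min |
| ash | 40 mM |  | 15 min |
| cedar | 80 mM |  | 15 min |

- spring (time / min: Z / %, L / %): 1.00: 13, 43; 2.50: 21, 21; 5.00: 30, 7; 8.00: 32, 8; 10.0: 33, 2
- noon (time / min: Z / %, L / %): 1.00: 9, 15; 2.50: 13, 6; 5.00: 12, 3; 8.00: 11, 1; 10.0: 12, 4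
- autumn (time / min: Z / %, L / %): 2.00: 6, 0; 4.00: 4, 2; 6.00: 5, 2; 8.00: 5, 2; 10.0: 5, 0

(scatter of a reading: 1.5 percentage points)

- "hardly changes" means that all values lie within two and a half points (for a concentration: within two and a half percent of the largest)

1. [Z] at the end for maple, larch, birch, ash, cedar, in this order
2. the course of these numbers from the first flask to the last (falls all the way / rises all the way / falls, then rises / rises, then falls / hardly changes)

In the spring run c_L read 2% of the charge at 10.0 min, and Z had stopped moving beyond the scatter, so I took the late readings as plateaus and the flasks at 15 min as standing on them. The means gave c_Z = 1.33 mM for spring, 2.10 mM for noon and 3.70 mM for autumn.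

I expected a first-order ring closure losing to a second-order route in L, which makes c_Z climb with the logarithm of the charge. So I carried one quantity: the rise in plateau c_Z per e-fold of charge. From spring to autumn it is 0.826 mM, the ring gain.

Single points would not do, since the autumn mean still carries about 0.496 mM of scatter. I therefore hung the line on the mean of the plateaus, 2.38 mM, at the geometric mean charge, 17.8 mM. My row was 1.33 mM, 1.90 mM, 2.48 mM, 3.05 mM and 3.62 mM.

The forecast, reckoned its own way, gave 1.44 mM, 1.9 mM, 2.37 mM, 2.86 mM and 3.35 mM, so its course was: rises all the way, “rising roughly logarithmically”.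

The flasks gave 1.41 mM, 1.88 mM, 2.38 mM, 2.90 mM and 3.43 mM: rises all the way.

    L → Z (k = 0.218 min⁻¹)
    2 L → X (k = 108 M⁻¹ min⁻¹)
    Z ⇌ Q (K = 1.30, k = 0.0207 min⁻¹)

Across the row the ring gain came to 0.729 mM, against my 0.826 mM. In cedar the reaction of two L to X is the largest single effect: with that step taken away the flask holds 62.8 mM of Z, not 3.43 mM. With the same step taken away, maple holds 3.92 mM of Z, not 1.41 mM, and the ring gain from maple to cedar becomes 21.2 mM.

(Readings and results were generated by integration with made-up constants, and the scatter is random.)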